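3 answers are asked: the excess at the end of violet, the excess at the end of grey, and which of the two flasks wins by it.

common to all: left-handed substrate 0.25 M; right-handed substrate 0.25 M

| flask | partner | precatalyst | remark | time |
|---|---|---|---|---|
| alpha | 0.18 M | 0.57 mM | run made earlier |  |
| violet | 0.275 M | 0.57 mM |  | 1.0 h |
| grey | 0.275 M | 0.20 mM |  | 1.0 h |

alpha run (percent of the left-handed substrate and right-handed substrate together charged)

| time / min | right-handed substrate / % | left-handed substrate / % | left-handed product / % |
|---|---|---|---|
| 3.00 | 49.3 | 48.6 | 1.0 |
| 4.00 | 49.3 | 49.1 | 0.9 |
| 6.00 | 49.1 | 49.4 | 1.6 |
| 10.0 | 48.1 | 47.2 | 1.2 |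
| 15.0 | 46.9 | 45.2 | 4.0 |
| 25.0 | 46.2 | 40.7 | 9.7 |
| 40.0 | 43.5 | 36.6 | 16.3 |

(readings scatter by 1 percentage point)

- free catalyst is single-handed; left-handed substrate and right-handed substrate are mirror images of each other, charged as a racemate, each of them at the stated concentration
- what was read earlier has a scatter of 1 percentage point, one standard deviation
- an excess is the difference of the two amounts in percent of their sum
- an excess is below zero if the other one leads
- no earlier run changes the charge of precatalyst; that part of a forecast is a guess

- the winner by excess of right-handed substrate over left-handed substrate among what is left of the two; "neither" if no more than 2 percentage points parts them (violet / grey / neither)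
- excess of right-handed substrate over left-handed substrate among what is left of the two at the end, violet
- excess of right-handed substrate over left-handed substrate among what is left of the two at the end, grey

- The alpha run at 40.0 min has 19.9% of both substrates reacted and an excess of 8.61%. Their ratio is 0.433. This excess yield, the excess divided by the fraction reacted, is the quantity carried.
- Objection: that is one reading, and the ratio may drift. The reading at 25.0 min gives 0.483, a gap that a scatter of 1 percentage point per reading covers, so the ratio stands.
- The fraction reacted is still needed. Partner is the limiting reagent, taken here as one partner per substrate, so the alpha run keeps 44.7% of its partner.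
- The alpha readings stay flat up to 10.0 min. Counting from there and treating partner as pseudo-first-order gives 0.0268 /min.
- First pass on violet: partner is 0.550 of the substrates charged, and the same constant gives 40.6% reacted.
- Objection: violet has less substrate on average than the alpha run. Putting that answer back scales the constant by the mean substrate left, so 38.2% reacts and the excess is 16.5%.
- Grey needs a guess, since no run changes precatalyst. Scaling the rate by 0.351 gives 20.6% on a first pass. A second pass gives 20.6% and an excess of 8.91%.
- The gap of 7.6 points exceeds the margin, so violet leads.
- The forecast says violet, with 18% and 9%, “assuming rate proportional to catalyst (a guess)” for grey. Its violet value stands above this reckoning.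

    partner + free catalyst + left-handed substrate → free catalyst + left-handed product (k = 23.6 /M²/s)
    partner + free catalyst + right-handed substrate → free catalyst + right-handed product (k = 10.7 /M²/s)
    left-handed substrate ⇌ right-handed substrate (k = 5.38 × 10⁻⁵ /s)
    partner + free catalyst → spent catalyst (k = 5.43 × 10⁻⁴ /M/s)
    partner + precatalyst → free catalyst + spent reagent (k = 5.96 × 10⁻⁴ /M/s)

- Violet gives 19.5% and grey 12.7%, so violet leads. Violet keeps 16% of its partner, so 46.1% has reacted, more than reckoned, and the excess yield turns that into 20.0%. A neighbouring flask is violet with 0.0014 M of precatalyst and keeps 4.5% of its partner. So 52.5% has reacted there, the excess yield gives 22.7%, and that neighbouring flask shows 22.7%.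

Readings and results were generated by integration from invented constants; noise was put on by code.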